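**Plan**

- Retrosynthesis, in order: the four benzyl ethers; ring C of the flavone (cut at O1–C2 and C4–C4a, back to an ortho-iodophenol, CO and an aryl acetylene); the cyclohexane at its C5–C6 bond (gem-dimethyl carbon to the neighbouring ring CH2); then C4–C5 (α-methylenation of a sulfone), C3–C4 (sulfone carbanion + terminal epoxide), C1–C6 (isopropenyl + epoxy alcohol) and aryl–prenyl.
- Feature that allows the ring closure: C6 of the cyclohexane carries two methyl groups, so it can arise from an isopropenyl group as a tertiary radical by hydrogen-atom transfer. C5 is a bare CH2, so it can be the terminal carbon of a 1,1-disubstituted alkene whose inner carbon (C4) holds a phenylsulfonyl group that is reduced off afterwards.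
- Forward order: aryl prenylation, allylic oxidation, asymmetric epoxidation, epoxide opening by isopropenyl, terminal epoxide, sulfone, vinyl sulfone, 6-endo radical closure of the cyclohexane, desulfonylation; then phenol release, iodination, carbonylative closure of ring C, hydrogenolysis.
- Stereochemistry: the carbinol carbon (C2) comes from Sharpless epoxidation of the (E)-allylic alcohol with L-(+)-diethyl tartrate; C1 comes from SN2 inversion at the epoxide CH by isopropenylMgBr/CuI. The ring closure creates no lasting stereocentre.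

Key step: step 9

Remark: in names, Ar = 2,6-bis(benzyloxy)-4-[(triisopropylsilyl)oxy]phenyl and Ar-methyl = ArCH2.
Remark: the cyclised sulfone formed in step 9 is expected as a mixture of epimers at the sulfonyl-bearing carbon; this centre becomes CH2 in step 10, so it is given without a stereodescriptor.
Remark: 3,5-bis(benzyloxy)phenol, prenyl bromide, isopropenylmagnesium bromide, methyl phenyl sulfone and 3,4-bis(benzyloxy)benzaldehyde are taken as purchasable.

**Step 1**
Reactants: 1 3,5-bis(benzyloxy)phenol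
Product: 2 [3,5-bis(benzyloxy)phenoxy]triisopropylsilane
Conditions: TIPSCl, imidazole, DMF, rt
Reagents that add atoms: triisopropylsilyl chloride, CC(C)[Si](Cl)(C(C)C)C(C)C
Why: Standard silyl ether formation puts a bulky, non-coordinating group on the one oxygen that must later be told apart from the two benzyl ethers (it becomes the pyranone oxygen).

**Step 2**
Reactants: 2 [3,5-bis(benzyloxy)phenoxy]triisopropylsilane; 3 prenyl bromide
Product: 5 1-Ar-3-methylbut-2-ene, via aryllithium 4 (not isolated)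
Conditions: n-BuLi, THF, 0 °C; then CuI (5 mol %), prenyl bromide, −78 °C → rt
Reagents that add atoms: none
Why: Directed ortho-metalation should occur at the carbon flanked by the two benzyloxy groups (the silyloxy group neither directs nor admits the base), and the aryllithium is then allylated by SN2 under CuI catalysis.

**Step 3**
Reactants: 5 1-Ar-3-methylbut-2-ene
Product: 7 (E)-4-Ar-2-methylbut-2-en-1-ol, via enal 6 (not isolated)
Conditions: SeO2 (20 mol %), t-BuOOH, CH2Cl2, rt; then NaBH4, MeOH, 0 °C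
Reagents that add atoms: tert-butyl hydroperoxide (oxygen relayed by catalytic SeO2), CC(C)(C)OO
Why: SeO2 allylic oxidation (ene reaction, then [2,3]-sigmatropic shift) attacks the (E)-methyl group of the trisubstituted alkene, and NaBH4 returns over-oxidised enal to the (E)-allylic alcohol.

**Step 4**
Reactants: 7 (E)-4-Ar-2-methylbut-2-en-1-ol
Product: 8 [(2S,3S)-3-(Ar-methyl)-2-methyloxiran-2-yl]methanol
Conditions: Ti(OiPr)4 (10 mol %), L-(+)-diethyl tartrate (12 mol %), t-BuOOH, 4 Å MS, CH2Cl2, −20 °C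
Reagents that add atoms: tert-butyl hydroperoxide, CC(C)(C)OO
Why: Sharpless asymmetric epoxidation of an (E)-2-methyl allylic alcohol with L-(+)-tartrate should deliver oxygen to the face that gives the (2S,3S)-epoxide, which fixes the configuration of the future tertiary carbinol.

**Step 5**
Reactants: 8 [(2S,3S)-3-(Ar-methyl)-2-methyloxiran-2-yl]methanol; 9 isopropenylmagnesium bromide
Product: 10 (2R,3S)-3-(Ar-methyl)-2,4-dimethylpent-4-ene-1,2-diol
Conditions: isopropenylMgBr (4 equiv), CuI (20 mol %), THF, −30 → 0 °C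
Reagents that add atoms: none
Why: CuI-catalysed SN2 opening of the 2,3-epoxy alcohol at C3, the only epoxide carbon that is not quaternary, proceeds with inversion and sets the second stereocentre anti to the tertiary hydroxyl while bringing in the isopropenyl group.

**Step 6**
Reactants: 10 (2R,3S)-3-(Ar-methyl)-2,4-dimethylpent-4-ene-1,2-diol
Product: 12 (2R)-2-[(2S)-1-Ar-3-methylbut-3-en-2-yl]-2-methyloxirane, via primary tosylate 11 (not isolated)
Conditions: NaH, 1-(p-toluenesulfonyl)imidazole, THF, 0 °C → rt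
Reagents that add atoms: none
Why: Selective sulfonylation of the primary alkoxide followed by internal displacement by the tertiary alkoxide (intramolecular Williamson reaction) gives the terminal epoxide without touching either stereocentre.

**Step 7**
Reactants: 12 (2R)-2-[(2S)-1-Ar-3-methylbut-3-en-2-yl]-2-methyloxirane; 13 methyl phenyl sulfone
Product: 15 (3S,4S)-4-(Ar-methyl)-3,5-dimethyl-1-(phenylsulfonyl)hex-5-en-3-ol, via lithiated sulfone 14 (not isolated)
Conditions: PhSO2CH3, n-BuLi, THF/DMPU, −78 °C → rt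
Reagents that add atoms: none
Why: The α-sulfonyl carbanion opens the 2,2-disubstituted epoxide at its CH2 carbon by SN2, which restores the tertiary alcohol and adds the carbon that will carry the activating sulfonyl group.

**Step 8**
Reactants: 15 (3S,4S)-4-(Ar-methyl)-3,5-dimethyl-1-(phenylsulfonyl)hex-5-en-3-ol
Product: 19 (4S,5S)-5-(Ar-methyl)-4,6-dimethyl-2-(phenylsulfonyl)hepta-1,6-dien-4-ol, via dilithio sulfone 16 (not isolated), via Mannich base 17 (not isolated), via ammonium iodide 18 (not isolated)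
Conditions: n-BuLi (2.2 equiv), THF, −78 °C; Eschenmoser's salt, −78 → 0 °C; then MeI, CH2Cl2, rt; then DBU, CH2Cl2, 0 °C → rt
Reagents that add atoms: Eschenmoser's salt (N,N-dimethylmethyleneiminium iodide), C=[N+](C)C.[I-]
Why: The α-sulfonyl carbanion is aminomethylated (Mannich reaction), and quaternisation followed by E1cB loss of trimethylamine under an amidine base too weak to form the tertiary alkoxide gives the 1,1-disubstituted vinyl sulfone without 5-endo oxa-Michael closure.

**Step 9**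
Reactants: 19 (4S,5S)-5-(Ar-methyl)-4,6-dimethyl-2-(phenylsulfonyl)hepta-1,6-dien-4-ol
Product: 20 (1S,2S)-2-(Ar-methyl)-1,3,3-trimethyl-5-(phenylsulfonyl)cyclohexan-1-ol
Conditions: Fe(acac)3 (30 mol %), PhSiH3 (3 equiv), EtOH/THF, 60 °C, high dilution
Reagents that add atoms: none
Why: Fe(acac)3 and PhSiH3 in ethanol form an Fe–H species that transfers a hydrogen atom to the terminal CH2 of the electron-rich isopropenyl group (Markovnikov), giving the tertiary radical at the future gem-dimethyl carbon; this nucleophilic radical adds to the unsubstituted terminus of the 2-(phenylsulfonyl)alkene, and the α-sulfonyl radical is reduced by divalent iron and protonated by the solvent. The closest known reaction type is the Fe(acac)3/PhSiH3 hydrogen-atom-transfer reductive coupling of an unactivated olefin with an electron-poor olefin (a radical Giese addition), used here intramolecularly. The cyclohexane closes in the 6-endo-trig mode along the chain C(radical)–CH–C(OH)–CH2–C(SO2Ph)=CH2. No lasting stereocentre is formed, because the new quaternary carbon bears two methyl groups; the sulfonyl-bearing carbon is set under substrate control (equatorial sulfone expected) and is erased in step 10, and the two existing stereocentres are not involved. The step needs hydrogen-atom transfer to the 1,1-disubstituted donor alkene rather than the acceptor, and 6-endo rather than 5-exo closure; the first follows from the polarity difference of the two alkenes, the second from the sulfonyl group on the inner alkene carbon, which makes attack at the CH2 terminus the only path to a stabilised radical.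

**Step 10**
Reactants: 20 (1S,2S)-2-(Ar-methyl)-1,3,3-trimethyl-5-(phenylsulfonyl)cyclohexan-1-ol
Product: 21 (1S,2S)-2-(Ar-methyl)-1,3,3-trimethylcyclohexan-1-ol
Conditions: 6% Na/Hg, Na2HPO4, MeOH/THF, −20 °C → rt
Reagents that add atoms: none
Why: Reductive desulfonylation by electron transfer from Na/Hg cleaves the C–S bond of the secondary alkyl phenyl sulfone and should leave benzyl ethers, silyl ether and tertiary alcohol intact.

**Step 11**
Reactants: 21 (1S,2S)-2-(Ar-methyl)-1,3,3-trimethylcyclohexan-1-ol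
Product: 22 3,5-bis(benzyloxy)-4-{[(1S,2S)-2-hydroxy-2,6,6-trimethylcyclohexyl]methyl}phenol
Conditions: TBAF, THF, 0 °C
Reagents that add atoms: none
Why: Fluoride cleaves the aryl silyl ether and frees the one phenol that lies para to the benzylic carbon.

**Step 12**
Reactants: 22 3,5-bis(benzyloxy)-4-{[(1S,2S)-2-hydroxy-2,6,6-trimethylcyclohexyl]methyl}phenol
Product: 23 3,5-bis(benzyloxy)-4-{[(1S,2S)-2-hydroxy-2,6,6-trimethylcyclohexyl]methyl}-2-iodophenol
Conditions: N-iodosuccinimide (1.0 equiv), CH2Cl2, −40 → 0 °C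
Reagents that add atoms: N-iodosuccinimide, O=C1CCC(=O)N1I
Why: Electrophilic iodination of the phenol occurs ortho to the free hydroxyl, and the two unsubstituted ring positions are equivalent by symmetry, so a single regioisomer should result.

**Step 13**
Reactants: 24 3,4-bis(benzyloxy)benzaldehyde
Product: 25 4-ethynyl-1,2-bis(benzyloxy)benzene
Conditions: dimethyl (1-diazo-2-oxopropyl)phosphonate, K2CO3, MeOH/THF, rt
Reagents that add atoms: Ohira–Bestmann reagent, COP(=O)(OC)C(=[N+]=[N-])C(C)=O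
Why: The Ohira–Bestmann variant of the Seyferth–Gilbert homologation converts an aryl aldehyde into the terminal alkyne under mild base.

**Step 14**
Reactants: 23 3,5-bis(benzyloxy)-4-{[(1S,2S)-2-hydroxy-2,6,6-trimethylcyclohexyl]methyl}-2-iodophenol; 25 4-ethynyl-1,2-bis(benzyloxy)benzene
Product: 27 5,7-bis(benzyloxy)-2-[3,4-bis(benzyloxy)phenyl]-6-{[(1S,2S)-2-hydroxy-2,6,6-trimethylcyclohexyl]methyl}-4H-chromen-4-one, via ynone 26 (not isolated)
Conditions: PdCl2(PPh3)2 (5 mol %), CO (1–5 bar), Et2NH, DMF, 60 °C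
Reagents that add atoms: carbon monoxide, [C-]#[O+]
Why: Carbonylative Sonogashira coupling gives the ortho-hydroxyaryl ynone, which the secondary amine helps to close by 6-endo conjugate addition of the phenol; because the free hydroxyl sits next to iodine and para to the benzylic carbon, the side chain ends at C6 of the flavone.

**Step 15**
Reactants: 27 5,7-bis(benzyloxy)-2-[3,4-bis(benzyloxy)phenyl]-6-{[(1S,2S)-2-hydroxy-2,6,6-trimethylcyclohexyl]methyl}-4H-chromen-4-one
Product: 28 2-(3,4-dihydroxyphenyl)-5,7-dihydroxy-6-{[(1S,2S)-2-hydroxy-2,6,6-trimethylcyclohexyl]methyl}-4H-chromen-4-one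
Conditions: H2 (1 atm), 10% Pd/C, EtOAc/MeOH, rt
Reagents that add atoms: none
Why: Hydrogenolysis of the four benzyl ethers under neutral conditions should free the phenols without ionising the tertiary alcohol, which under acid would close onto a neighbouring phenol.

**Compound list**

1 | 3,5-bis(benzyloxy)phenol | Oc1cc(OCc2ccccc2)cc(OCc2ccccc2)c1 | starting material
2 | [3,5-bis(benzyloxy)phenoxy]triisopropylsilane | CC(C)[Si](Oc1cc(OCc2ccccc2)cc(OCc2ccccc2)c1)(C(C)C)C(C)C | intermediate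
3 | prenyl bromide (1-bromo-3-methylbut-2-ene) | CC(C)=CCBr | starting material
4 | aryllithium Ar–Li, lithiated between the two benzyloxy groups (formed in the flask, step 2) | [Li]c1c(OCc2ccccc2)cc(O[Si](C(C)C)(C(C)C)C(C)C)cc1OCc1ccccc1 | intermediate
5 | 1-Ar-3-methylbut-2-ene | CC(C)=CCc1c(OCc2ccccc2)cc(O[Si](C(C)C)(C(C)C)C(C)C)cc1OCc1ccccc1 | intermediate
6 | (E)-4-Ar-2-methylbut-2-enal (formed in the flask, step 3) | O=C/C(C)=C/Cc1c(OCc2ccccc2)cc(O[Si](C(C)C)(C(C)C)C(C)C)cc1OCc1ccccc1 | intermediate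
7 | (E)-4-Ar-2-methylbut-2-en-1-ol | OC/C(C)=C/Cc1c(OCc2ccccc2)cc(O[Si](C(C)C)(C(C)C)C(C)C)cc1OCc1ccccc1 | intermediate
8 | [(2S,3S)-3-(Ar-methyl)-2-methyloxiran-2-yl]methanol | OC[C@](C)(O1)[C@@H]1Cc1c(OCc2ccccc2)cc(O[Si](C(C)C)(C(C)C)C(C)C)cc1OCc1ccccc1 | intermediate
9 | isopropenylmagnesium bromide | CC(=C)[Mg]Br | starting material
10 | (2R,3S)-3-(Ar-methyl)-2,4-dimethylpent-4-ene-1,2-diol | OC[C@](C)(O)[C@H](C(C)=C)Cc1c(OCc2ccccc2)cc(O[Si](C(C)C)(C(C)C)C(C)C)cc1OCc1ccccc1 | intermediate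
11 | (2R,3S)-3-(Ar-methyl)-2-hydroxy-2,4-dimethylpent-4-en-1-yl 4-methylbenzenesulfonate (formed in the flask, step 6) | Cc1ccc(S(=O)(=O)OC[C@](C)(O)[C@H](C(C)=C)Cc2c(OCc3ccccc3)cc(O[Si](C(C)C)(C(C)C)C(C)C)cc2OCc2ccccc2)cc1 | intermediate
12 | (2R)-2-[(2S)-1-Ar-3-methylbut-3-en-2-yl]-2-methyloxirane | C1O[C@]1(C)[C@H](C(C)=C)Cc1c(OCc2ccccc2)cc(O[Si](C(C)C)(C(C)C)C(C)C)cc1OCc1ccccc1 | intermediate
13 | methyl phenyl sulfone | CS(=O)(=O)c1ccccc1 | starting material
14 | [(phenylsulfonyl)methyl]lithium (formed in the flask, step 7) | [Li]CS(=O)(=O)c1ccccc1 | intermediate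
15 | (3S,4S)-4-(Ar-methyl)-3,5-dimethyl-1-(phenylsulfonyl)hex-5-en-3-ol | O=S(=O)(CC[C@](C)(O)[C@H](C(C)=C)Cc1c(OCc2ccccc2)cc(O[Si](C(C)C)(C(C)C)C(C)C)cc1OCc1ccccc1)c1ccccc1 | intermediate
16 | C,O-dilithio derivative of 15, lithiated at the sulfonyl-bearing carbon and at oxygen (formed in the flask, step 8) | [Li]C(C[C@](C)(O[Li])[C@H](C(C)=C)Cc1c(OCc2ccccc2)cc(O[Si](C(C)C)(C(C)C)C(C)C)cc1OCc1ccccc1)S(=O)(=O)c1ccccc1 | intermediate
17 | (4S,5S)-5-(Ar-methyl)-1-(dimethylamino)-4,6-dimethyl-2-(phenylsulfonyl)hept-6-en-4-ol, epimers at C2 (formed in the flask, step 8) | CN(C)CC(C[C@](C)(O)[C@H](C(C)=C)Cc1c(OCc2ccccc2)cc(O[Si](C(C)C)(C(C)C)C(C)C)cc1OCc1ccccc1)S(=O)(=O)c1ccccc1 | intermediate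
18 | N-methyl ammonium iodide of 17 (formed in the flask, step 8) | C[N+](C)(C)CC(C[C@](C)(O)[C@H](C(C)=C)Cc1c(OCc2ccccc2)cc(O[Si](C(C)C)(C(C)C)C(C)C)cc1OCc1ccccc1)S(=O)(=O)c1ccccc1.[I-] | intermediate
19 | (4S,5S)-5-(Ar-methyl)-4,6-dimethyl-2-(phenylsulfonyl)hepta-1,6-dien-4-ol | C=C(C[C@](C)(O)[C@H](C(C)=C)Cc1c(OCc2ccccc2)cc(O[Si](C(C)C)(C(C)C)C(C)C)cc1OCc1ccccc1)S(=O)(=O)c1ccccc1 | intermediate
20 | (1S,2S)-2-(Ar-methyl)-1,3,3-trimethyl-5-(phenylsulfonyl)cyclohexan-1-ol, epimers at C5 | CC1(C)CC(S(=O)(=O)c2ccccc2)C[C@](C)(O)[C@H]1Cc1c(OCc2ccccc2)cc(O[Si](C(C)C)(C(C)C)C(C)C)cc1OCc1ccccc1 | intermediate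
21 | (1S,2S)-2-(Ar-methyl)-1,3,3-trimethylcyclohexan-1-ol | CC1(C)CCC[C@](C)(O)[C@H]1Cc1c(OCc2ccccc2)cc(O[Si](C(C)C)(C(C)C)C(C)C)cc1OCc1ccccc1 | intermediate
22 | 3,5-bis(benzyloxy)-4-{[(1S,2S)-2-hydroxy-2,6,6-trimethylcyclohexyl]methyl}phenol | CC1(C)CCC[C@](C)(O)[C@H]1Cc1c(OCc2ccccc2)cc(O)cc1OCc1ccccc1 | intermediate
23 | 3,5-bis(benzyloxy)-4-{[(1S,2S)-2-hydroxy-2,6,6-trimethylcyclohexyl]methyl}-2-iodophenol | CC1(C)CCC[C@](C)(O)[C@H]1Cc1c(OCc2ccccc2)cc(O)c(I)c1OCc1ccccc1 | intermediate
24 | 3,4-bis(benzyloxy)benzaldehyde | O=Cc1ccc(OCc2ccccc2)c(OCc2ccccc2)c1 | starting material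
25 | 4-ethynyl-1,2-bis(benzyloxy)benzene | C#Cc1ccc(OCc2ccccc2)c(OCc2ccccc2)c1 | intermediate
26 | 1-[2,4-bis(benzyloxy)-6-hydroxy-3-{[(1S,2S)-2-hydroxy-2,6,6-trimethylcyclohexyl]methyl}phenyl]-3-[3,4-bis(benzyloxy)phenyl]prop-2-yn-1-one (formed in the flask, step 14) | CC1(C)CCC[C@](C)(O)[C@H]1Cc1c(OCc2ccccc2)cc(O)c(C(=O)C#Cc2ccc(OCc3ccccc3)c(OCc3ccccc3)c2)c1OCc1ccccc1 | intermediate
27 | 5,7-bis(benzyloxy)-2-[3,4-bis(benzyloxy)phenyl]-6-{[(1S,2S)-2-hydroxy-2,6,6-trimethylcyclohexyl]methyl}-4H-chromen-4-one | CC1(C)CCC[C@](C)(O)[C@H]1Cc1c(OCc2ccccc2)cc2oc(-c3ccc(OCc4ccccc4)c(OCc4ccccc4)c3)cc(=O)c2c1OCc1ccccc1 | intermediate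
28 | 2-(3,4-dihydroxyphenyl)-5,7-dihydroxy-6-{[(1S,2S)-2-hydroxy-2,6,6-trimethylcyclohexyl]methyl}-4H-chromen-4-one | CC1(C)CCC[C@](C)(O)[C@H]1Cc1c(O)cc2oc(-c3ccc(O)c(O)c3)cc(=O)c2c1O | target

**Step count**

Total steps: 15. Longest linear sequence: 14 (steps 1–12, 14, 15); step 13 is a one-step side branch.

**Steps most likely to fail**

1. Step 9 (key step). The tertiary radical may be quenched before it cyclises (net hydrogenation of the isopropenyl group), the vinyl sulfone may be reduced directly, or reversible hydrogen-atom transfer may move the double bond to the tetrasubstituted position and erode the neighbouring stereocentre. The fallback sets out from diol 10 and comes back at 21. It moves the activating group into the ring as a ketone, so that an enone (the acceptor class with the closest intramolecular precedent) takes the radical, and the helper is removed differently. Oxidation of the primary hydroxyl of 10 (SO3·pyridine, DMSO, Et3N) would give (2R,3S)-3-(Ar-methyl)-2-hydroxy-2,4-dimethylpent-4-enal F1. Vinylmagnesium bromide would add to give (4R,5S)-5-(Ar-methyl)-4,6-dimethylhepta-1,6-diene-3,4-diol F2, and MnO2 would oxidise the allylic carbinol to (4R,5S)-5-(Ar-methyl)-4-hydroxy-4,6-dimethylhepta-1,6-dien-3-one F3. Fe(acac)3/PhSiH3 would then close the same bond 6-endo onto the vinyl ketone to give (2R,3S)-3-(Ar-methyl)-2-hydroxy-2,4,4-trimethylcyclohexan-1-one F4. NaBH4 would reduce the ketone to (1R,6S)-6-(Ar-methyl)-1,5,5-trimethylcyclohexane-1,2-diol F5. MsCl/Et3N would sulfonylate only the secondary hydroxyl to give (2R,3S)-3-(Ar-methyl)-2-hydroxy-2,4,4-trimethylcyclohexyl methanesulfonate F6. LiEt3BH would then deliver hydride to the secondary carbon, directly or through the transient epoxide closed by the tertiary alkoxide, without breaking the tertiary C–O bond, to give 21.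

2. Step 5. SN2 attack of the bulky sp2 organocopper reagent (isopropenylMgBr/CuI) at the hindered secondary epoxide carbon may be slow, so that halohydrin formation by MgBr2 or epoxide migration takes over. The fallback sets out from epoxy alcohol 8 and comes back at diol 10; it uses a small linear sp nucleophile and builds the isopropenyl group afterwards. Diethyl[(trimethylsilyl)ethynyl]aluminium F7 (from trimethylsilylacetylene, n-BuLi and Et2AlCl) would open 8 at C3 with inversion to give (2R,3S)-3-(Ar-methyl)-2-methyl-5-(trimethylsilyl)pent-4-yne-1,2-diol F8. K2CO3 in methanol would give the terminal alkyne (2R,3S)-3-(Ar-methyl)-2-methylpent-4-yne-1,2-diol F9. Cp2ZrCl2-catalysed methylalumination (Me3Al, Cp2ZrCl2, CH2Cl2), which places the methyl group on the inner alkyne carbon, followed by protonolysis with water, would give 10.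

3. Step 14. Oxidative addition into the electron-rich, doubly ortho-substituted C–I bond may be slow; non-carbonylative Sonogashira coupling followed by closure to a benzofuran, or 5-exo closure to the aurone, may compete. The fallback sets out from phenol 22 (it also replaces step 12) and comes back at 27; it builds the ynone without palladium or CO. Ortho-formylation of 22 (MgCl2, Et3N, paraformaldehyde, MeCN, reflux) would give 4,6-bis(benzyloxy)-2-hydroxy-5-{[(1S,2S)-2-hydroxy-2,6,6-trimethylcyclohexyl]methyl}benzaldehyde F10. Excess {[3,4-bis(benzyloxy)phenyl]ethynyl}lithium F11 (from 25 and n-BuLi, THF, −78 °C) would add to give the propargylic alcohol 1-[2,4-bis(benzyloxy)-6-hydroxy-3-{[(1S,2S)-2-hydroxy-2,6,6-trimethylcyclohexyl]methyl}phenyl]-3-[3,4-bis(benzyloxy)phenyl]prop-2-yn-1-ol F12. MnO2 would oxidise it to ynone 26, and Et2NH in ethanol would close 26 6-endo to 27.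

**Further compounds**

F1 | step 9 | (2R,3S)-3-(Ar-methyl)-2-hydroxy-2,4-dimethylpent-4-enal | O=C[C@](C)(O)[C@H](C(C)=C)Cc1c(OCc2ccccc2)cc(O[Si](C(C)C)(C(C)C)C(C)C)cc1OCc1ccccc1
F2 | step 9 | (4R,5S)-5-(Ar-methyl)-4,6-dimethylhepta-1,6-diene-3,4-diol, epimers at C3 | C=CC(O)[C@](C)(O)[C@H](C(C)=C)Cc1c(OCc2ccccc2)cc(O[Si](C(C)C)(C(C)C)C(C)C)cc1OCc1ccccc1
F3 | step 9 | (4R,5S)-5-(Ar-methyl)-4-hydroxy-4,6-dimethylhepta-1,6-dien-3-one | C=CC(=O)[C@](C)(O)[C@H](C(C)=C)Cc1c(OCc2ccccc2)cc(O[Si](C(C)C)(C(C)C)C(C)C)cc1OCc1ccccc1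
F4 | step 9 | (2R,3S)-3-(Ar-methyl)-2-hydroxy-2,4,4-trimethylcyclohexan-1-one | CC1(C)CCC(=O)[C@](C)(O)[C@H]1Cc1c(OCc2ccccc2)cc(O[Si](C(C)C)(C(C)C)C(C)C)cc1OCc1ccccc1
F5 | step 9 | (1R,6S)-6-(Ar-methyl)-1,5,5-trimethylcyclohexane-1,2-diol, epimers at C2 | CC1(C)CCC(O)[C@](C)(O)[C@H]1Cc1c(OCc2ccccc2)cc(O[Si](C(C)C)(C(C)C)C(C)C)cc1OCc1ccccc1
F6 | step 9 | (2R,3S)-3-(Ar-methyl)-2-hydroxy-2,4,4-trimethylcyclohexyl methanesulfonate, epimers at C1 | CC1(C)CCC(OS(C)(=O)=O)[C@](C)(O)[C@H]1Cc1c(OCc2ccccc2)cc(O[Si](C(C)C)(C(C)C)C(C)C)cc1OCc1ccccc1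
F7 | step 5 | diethyl[(trimethylsilyl)ethynyl]aluminium | CC[Al](CC)C#C[Si](C)(C)C
F8 | step 5 | (2R,3S)-3-(Ar-methyl)-2-methyl-5-(trimethylsilyl)pent-4-yne-1,2-diol | OC[C@](C)(O)[C@H](C#C[Si](C)(C)C)Cc1c(OCc2ccccc2)cc(O[Si](C(C)C)(C(C)C)C(C)C)cc1OCc1ccccc1
F9 | step 5 | (2R,3S)-3-(Ar-methyl)-2-methylpent-4-yne-1,2-diol | OC[C@](C)(O)[C@H](C#C)Cc1c(OCc2ccccc2)cc(O[Si](C(C)C)(C(C)C)C(C)C)cc1OCc1ccccc1
F10 | step 14 | 4,6-bis(benzyloxy)-2-hydroxy-5-{[(1S,2S)-2-hydroxy-2,6,6-trimethylcyclohexyl]methyl}benzaldehyde | CC1(C)CCC[C@](C)(O)[C@H]1Cc1c(OCc2ccccc2)cc(O)c(C=O)c1OCc1ccccc1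
F11 | step 14 | {[3,4-bis(benzyloxy)phenyl]ethynyl}lithium | [Li]C#Cc1ccc(OCc2ccccc2)c(OCc2ccccc2)c1
F12 | step 14 | 1-[2,4-bis(benzyloxy)-6-hydroxy-3-{[(1S,2S)-2-hydroxy-2,6,6-trimethylcyclohexyl]methyl}phenyl]-3-[3,4-bis(benzyloxy)phenyl]prop-2-yn-1-ol, epimers at the carbinol | CC1(C)CCC[C@](C)(O)[C@H]1Cc1c(OCc2ccccc2)cc(O)c(C(O)C#Cc2ccc(OCc3ccccc3)c(OCc3ccccc3)c2)c1OCc1ccccc1
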